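**Plan**

1. Numbering: carbocycle C1–C6 (C2 Br; C3 Cl and CH3; C6 bonded to C7), oxane O–C7(CH3)–C8(OAc)–C9–C10(Br)–C11(CH3)2. The retrosynthesis cuts, in order: C3–Cl and C2–Br (back through bromohydrin and epoxide to a C2=C3 alkene) and the acetyl group; C6–C1 together with C5–C4 ([4+2] of isoprene on C5=C6); O–C11 with C10–Br (bromoetherification); C6–C7 (ethynyl addition to a methyl ketone); C8–O (α-oxygenation of 6-methylhept-5-en-2-one).
2. Enabling feature: O8 and C6 stand cis on the neighbouring oxane carbons C8 and C7, so one carbonyl carbon can tie them into a cis-fused α-methylene-γ-butyrolactone (O8–C(=O)–C6=C5H2). This temporary ring makes C5=C6 a dienophile, sends the isoprene methyl to C3, leaves one face open (sets C6), and beforehand enforces the chair that sets C10. Its carbon is cut out again as CO with retention at C6.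
3. Forward: chain (steps 1–2), temporary lactone (3), oxane ring (4), carbocycle by Diels–Alder reaction as the last ring of the skeleton (5), lactone carbon out (6–7), acetate (8), halogens (9–11).
4. Stereochemistry: C8 from L-proline; C7 by chelation control; C10 by the chair-like bromoetherification; C6 by convex-face cycloaddition plus retentive decarbonylation; C2 and C3 by catalyst-controlled epoxidation and two anti openings, the second with a 1,2-shift of bromine.

Key step: step 5

Remark: the target as drawn is 2S,3S,6S,7R,8R,10R, with Br, Cl and the oxanyl group all equatorial on the carbocycle (Br cis, Cl trans to the oxanyl group). Direct BrCl addition to the cyclohexene would give the trans-diaxial adduct of the other face, hence the three-step halogen sequence.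

**Route**

Step 1
Reactants: 1 6-methylhept-5-en-2-one
Product: 3 (3R)-3-hydroxy-6-methylhept-5-en-2-one, via aminooxy ketone 2 (not isolated)
Conditions: L-proline (20 mol %), PhNO (added slowly; 1 in threefold excess), DMSO, rt; then CuSO4·5H2O (30 mol %), MeOH, 0 °C
Reagents that add atoms: nitrosobenzene, O=Nc1ccccc1
Why: Proline-catalysed α-aminoxylation (O-nitroso aldol reaction) engages only the ketone through its more substituted enamine, so oxygen enters at C8 and not at the methyl group, the carboxylic acid of L-proline delivers PhN=O to one enamine face so that C8 is formed as R, and CuSO4 then cleaves the N–O bond without touching the stereocentre or the alkene.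

Step 2
Reactants: 3 (3R)-3-hydroxy-6-methylhept-5-en-2-one; 4 ethynylmagnesium bromide
Product: 5 (3R,4R)-3,7-dimethyloct-6-en-1-yne-3,4-diol
Conditions: HC≡CMgBr (3.5 equiv), THF, −78 → 0 °C; aq. NH4Cl
Reagents that add atoms: ethynylmagnesium bromide (4), C#C[Mg]Br
Why: Cram-chelate-controlled Grignard addition, in which the magnesium alkoxide of the α-hydroxy ketone chelates the carbonyl oxygen and the ethynyl group enters from the side of the small H on C8 (anti to the prenyl CH2), setting the tertiary carbinol C7 as R, while the weakly basic acetylide does not enolise the ketone.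

Step 3
Reactants: 5 (3R,4R)-3,7-dimethyloct-6-en-1-yne-3,4-diol
Product: 6 (4R,5R)-4-hydroxy-4-methyl-3-methylidene-5-(3-methylbut-2-en-1-yl)oxolan-2-one
Conditions: PdI2 (5 mol %), PBu3 (10 mol %), CO (7 atm), MeCN, 70 °C
Reagents that add atoms: carbon monoxide, [C-]#[O+]
Why: Pd-catalysed cyclocarbonylation of a but-3-yn-1-ol, in which the secondary C8 hydroxyl, CO and palladium give an alkoxycarbonylpalladium species that adds syn and intramolecularly across the alkyne (5-exo-dig) before protonolysis, whereas the tertiary C7 hydroxyl could only close a strained four-membered lactone, and no stereocentre is touched.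

Step 4
Reactants: 6 (4R,5R)-4-hydroxy-4-methyl-3-methylidene-5-(3-methylbut-2-en-1-yl)oxolan-2-one
Product: 7 (3aR,6R,7aR)-6-bromo-3a,5,5-trimethyl-3-methylidenehexahydro-2H-furo[3,2-b]pyran-2-one
Conditions: 2,4,4,6-tetrabromocyclohexa-2,5-dien-1-one (TBCO, 1.2 equiv), MeNO2, 0 °C → rt, dark
Reagents that add atoms: 2,4,4,6-tetrabromocyclohexa-2,5-dien-1-one, O=C1C(Br)=CC(Br)(Br)C=C1Br
Why: Bromoetherification by 6-endo Markovnikov attack of the tertiary C7 hydroxyl on C11 of the bromonium ion of the electron-rich trisubstituted alkene (the electron-poor methylene lactone is inert to Br+), through a chair in which C–Br is equatorial and the lactone carbon C6 must be equatorial because an axial C6 would push its exocyclic CH2 against the axial C11 methyl, which places the C7 methyl and O8 axial and sets C10 as R, trans to O8.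

Step 5
Reactants: 7 (3aR,6R,7aR)-6-bromo-3a,5,5-trimethyl-3-methylidenehexahydro-2H-furo[3,2-b]pyran-2-one; 8 isoprene
Product: 9 (3R,3aR,6R,7aR)-6-bromo-3a,4',5,5-tetramethylhexahydro-2H-spiro[furo[3,2-b]pyran-3,1'-cyclohex[3]en]-2-one
Conditions: isoprene (5 equiv), Me2AlCl (0.3 equiv), CH2Cl2, −40 → 0 °C
Reagents that add atoms: isoprene (8), C=CC(C)=C
Why: Lewis acid-promoted Diels–Alder reaction in which isoprene adds in one concerted, asynchronous step across the exocyclic C5=C6 bond of the α-methylene-γ-butyrolactone, whose LUMO is lowered by Me2AlCl on the lactone carbonyl; the closest known reaction type is the spiroannulation of α-methylene lactones with 2-substituted butadienes. The carbocycle is closed by intermolecular [4+2] cycloaddition, which forms C5–C4 and C6–C1 at once and leaves the C2=C3 double bond where the halogens are needed, while neither ring of the bicycle is opened. The regioselectivity needed (methyl on C3, 1,4 to the carbonyl-bearing C6) follows from the match of the largest LUMO coefficient (C5) with the largest HOMO coefficient of isoprene (the CH2 next to the methyl-bearing carbon) and is raised by the Lewis acid. The only new stereocentre is the spiro carbon C6, and it is controlled by the cis-fused lactone–oxane bicycle: the C7–O bond stands nearly perpendicular to the enoate plane and blocks the concave face, so the diene adds to the convex face (that of the C7 methyl and H8) and C1 ends up syn to the C7 methyl. Endo/exo selectivity is irrelevant because isoprene has no stereogenic terminus, and the secondary bromide and the ether are inert to the mild Lewis acid at low temperature. The lactone carbonyl carbon thus serves as activating group, regiochemical director and stereochemical tether, and it is removed with retention in steps 6 and 7.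

Step 6
Reactants: 9 (3R,3aR,6R,7aR)-6-bromo-3a,4',5,5-tetramethylhexahydro-2H-spiro[furo[3,2-b]pyran-3,1'-cyclohex[3]en]-2-one
Product: 10 (3R,3aR,6R,7aR)-6-bromo-3a,4',5,5-tetramethylhexahydro-2H-spiro[furo[3,2-b]pyran-3,1'-cyclohex[3]en]-2-ol (both anomers)
Conditions: i-Bu2AlH (1.2 equiv), CH2Cl2, −78 °C; aq. potassium sodium tartrate
Reagents that add atoms: none
Why: Partial reduction of a lactone with i-Bu2AlH at low temperature stops at the stable aluminium hemiacetal, which gives the five-membered lactol on work-up, the secondary bromide and the alkene being inert and the configuration of the new hemiacetal carbon being of no consequence because that carbon is lost in the next step.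

Step 7
Reactants: 10 (3R,3aR,6R,7aR)-6-bromo-3a,4',5,5-tetramethylhexahydro-2H-spiro[furo[3,2-b]pyran-3,1'-cyclohex[3]en]-2-ol
Product: 11 (2R,3R,5R)-5-bromo-2,6,6-trimethyl-2-[(1S)-4-methylcyclohex-3-en-1-yl]oxan-3-ol
Conditions: RhCl(PPh3)3 (1.2 equiv), N-methylpyrrolidinone, 130 °C
Reagents that add atoms: none
Why: Tsuji–Wilkinson decarbonylation of the ring-opened γ-hydroxy aldehyde tautomer of the lactol (the reaction type that shortens aldoses by one carbon), in which oxidative addition of the formyl C–H bond, CO extrusion and C–H reductive elimination replace the formyl group on C6 by H with retention, so that the configuration fixed in step 5 becomes 6S and O8 is set free.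

Step 8
Reactants: 11 (2R,3R,5R)-5-bromo-2,6,6-trimethyl-2-[(1S)-4-methylcyclohex-3-en-1-yl]oxan-3-ol
Product: 12 (2R,3R,5R)-5-bromo-2,6,6-trimethyl-2-[(1S)-4-methylcyclohex-3-en-1-yl]oxan-3-yl acetate
Conditions: Ac2O, DMAP (cat.), pyridine, CH2Cl2, rt
Reagents that add atoms: acetic anhydride, CC(=O)OC(C)=O
Why: DMAP-catalysed acylation of the hindered axial secondary alcohol installs the acetate of the target and affects no stereocentre.

Step 9
Reactants: 12 (2R,3R,5R)-5-bromo-2,6,6-trimethyl-2-[(1S)-4-methylcyclohex-3-en-1-yl]oxan-3-yl acetate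
Product: 13 (2R,3R,5R)-5-bromo-2,6,6-trimethyl-2-[(1R,3S,6S)-6-methyl-7-oxabicyclo[4.1.0]heptan-3-yl]oxan-3-yl acetate
Conditions: D-fructose-derived Shi ketone (30 mol %), KHSO5 (as 2KHSO5·KHSO4·K2SO4), K2CO3, Bu4NHSO4, MeCN/dimethoxymethane/aq. Na2B4O7 buffer, 0 °C
Reagents that add atoms: potassium peroxymonosulfate, [K+].[O-]S(=O)(=O)OO
Why: Shi asymmetric epoxidation (chiral dioxirane, spiro transition state) of the only alkene, where the catalyst and not the remote C6 substituent selects the face, and the D-fructose-derived ketone is expected to oxidise the face that it oxidises in 1-substituted cyclohexenes, giving the 2R,3S epoxide with oxygen trans to the oxanyl group.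

Step 10
Reactants: 13 (2R,3R,5R)-5-bromo-2,6,6-trimethyl-2-[(1R,3S,6S)-6-methyl-7-oxabicyclo[4.1.0]heptan-3-yl]oxan-3-yl acetate
Product: 14 (2R,3R,5R)-5-bromo-2-[(1S,3R,4R)-4-bromo-3-hydroxy-4-methylcyclohexyl]-2,6,6-trimethyloxan-3-yl acetate
Conditions: anhydrous HBr (1.1 equiv, solution in Et2O), Et2O, −40 °C
Reagents that add atoms: hydrogen bromide, Br
Why: Acid-mediated epoxide opening in which the Markovnikov and Fürst–Plattner preferences coincide, so that bromide attacks the tertiary C3 axially with inversion from the face cis to the oxanyl group and gives the trans-diaxial bromohydrin (3R bromide, 2R alcohol).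

Step 11
Reactants: 14 (2R,3R,5R)-5-bromo-2-[(1S,3R,4R)-4-bromo-3-hydroxy-4-methylcyclohexyl]-2,6,6-trimethyloxan-3-yl acetate
Product: 17 8-acetylcaespitol, via chlorosulfite 15 (not isolated), via bromonium chloride 16 (not isolated)
Conditions: SOCl2 (1.5 equiv), pyridine (3 equiv), CH2Cl2, −30 → 0 °C
Reagents that add atoms: thionyl chloride, O=S(Cl)Cl
Why: Substitution with neighbouring-group participation (the classical chemistry of β-bromo alcohols), in which the chlorosulfite of the axial C2 hydroxyl is displaced from behind by the antiperiplanar axial bromine and chloride opens the bromonium ion at the tertiary carbon C3 anti to bromine, so that bromine ends on C2 and chlorine on C3, trans and both equatorial, with inversion at both carbons (2S,3S).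

**Compound list**

1 | 6-methylhept-5-en-2-one | CC(=O)CCC=C(C)C | starting material
2 | (3R)-6-methyl-3-[(phenylamino)oxy]hept-5-en-2-one | CC(=O)[C@H](ONc1ccccc1)CC=C(C)C | intermediate
3 | (3R)-3-hydroxy-6-methylhept-5-en-2-one | CC(=O)[C@H](O)CC=C(C)C | intermediate
4 | ethynylmagnesium bromide | C#C[Mg]Br | starting material
5 | (3R,4R)-3,7-dimethyloct-6-en-1-yne-3,4-diol | C#C[C@@](C)(O)[C@H](O)CC=C(C)C | intermediate
6 | (4R,5R)-4-hydroxy-4-methyl-3-methylidene-5-(3-methylbut-2-en-1-yl)oxolan-2-one | C=C1C(=O)O[C@H](CC=C(C)C)[C@]1(C)O | intermediate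
7 | (3aR,6R,7aR)-6-bromo-3a,5,5-trimethyl-3-methylidenehexahydro-2H-furo[3,2-b]pyran-2-one (cis-fused; Br trans to the lactone oxygen) | C=C1C(=O)O[C@@H]2C[C@@H](Br)C(C)(C)O[C@]12C | intermediate
8 | isoprene (2-methylbuta-1,3-diene) | C=CC(C)=C | starting material
9 | (3R,3aR,6R,7aR)-6-bromo-3a,4',5,5-tetramethylhexahydro-2H-spiro[furo[3,2-b]pyran-3,1'-cyclohex[3]en]-2-one (spiro carbon C6; C1 syn to the C7 methyl) | O=C1O[C@@H]2C[C@@H](Br)C(C)(C)O[C@]2(C)[C@]13CCC(C)=CC3 | intermediate
10 | (3R,3aR,6R,7aR)-6-bromo-3a,4',5,5-tetramethylhexahydro-2H-spiro[furo[3,2-b]pyran-3,1'-cyclohex[3]en]-2-ol (lactol, both anomers) | OC1O[C@@H]2C[C@@H](Br)C(C)(C)O[C@]2(C)[C@]13CCC(C)=CC3 | intermediate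
11 | (2R,3R,5R)-5-bromo-2,6,6-trimethyl-2-[(1S)-4-methylcyclohex-3-en-1-yl]oxan-3-ol | O[C@@H]1C[C@@H](Br)C(C)(C)O[C@]1(C)[C@H]1CCC(C)=CC1 | intermediate
12 | (2R,3R,5R)-5-bromo-2,6,6-trimethyl-2-[(1S)-4-methylcyclohex-3-en-1-yl]oxan-3-yl acetate | CC(=O)O[C@@H]1C[C@@H](Br)C(C)(C)O[C@]1(C)[C@H]1CCC(C)=CC1 | intermediate
13 | (2R,3R,5R)-5-bromo-2,6,6-trimethyl-2-[(1R,3S,6S)-6-methyl-7-oxabicyclo[4.1.0]heptan-3-yl]oxan-3-yl acetate (epoxide oxygen trans to the oxanyl group) | CC(=O)O[C@@H]1C[C@@H](Br)C(C)(C)O[C@]1(C)[C@H]1CC[C@]2(C)O[C@@H]2C1 | intermediate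
14 | (2R,3R,5R)-5-bromo-2-[(1S,3R,4R)-4-bromo-3-hydroxy-4-methylcyclohexyl]-2,6,6-trimethyloxan-3-yl acetate (trans-diaxial bromohydrin) | CC(=O)O[C@@H]1C[C@@H](Br)C(C)(C)O[C@]1(C)[C@H]1CC[C@@](C)(Br)[C@H](O)C1 | intermediate
15 | chlorosulfite ester of 14 (O–S(=O)Cl on C2) | CC(=O)O[C@@H]1C[C@@H](Br)C(C)(C)O[C@]1(C)[C@H]1CC[C@@](C)(Br)[C@H](OS(=O)Cl)C1 | intermediate
16 | bromonium chloride ion pair (Br bridging C2 and C3 on the face cis to the oxanyl group) | CC(=O)O[C@@H]1C[C@@H](Br)C(C)(C)O[C@]1(C)[C@H]1CC[C@@]2(C)[Br+][C@H]2C1.[Cl-] | intermediate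
17 | 8-acetylcaespitol, (2R,3R,5R)-5-bromo-2-[(1S,3S,4S)-3-bromo-4-chloro-4-methylcyclohexyl]-2,6,6-trimethyloxan-3-yl acetate | CC(=O)O[C@@H]1C[C@@H](Br)C(C)(C)O[C@]1(C)[C@H]1CC[C@](C)(Cl)[C@@H](Br)C1 | target

**Step count and risks**

Total step count: 11. Longest linear sequence: 11 steps (from 1).

Steps most likely to fail:

Step 11. What may go wrong: chloride may open the bromonium ion at the secondary carbon C2 (diaxial opening with overall retention) instead of at the tertiary C3, and the tertiary bromide may lose HBr. The fallback sets out from 14 and returns at 17, and replaces kinetic capture by an equilibration. The hydroxyl of 14 is exchanged for chloride under ion-pair return conditions (SOCl2 in 1,4-dioxane, no base), which should give the trans-diaxial 2-chloro-3-bromide (2R,3R,5R)-5-bromo-2-[(1S,3R,4R)-4-bromo-3-chloro-4-methylcyclohexyl]-2,6,6-trimethyloxan-3-yl acetate F1. F1 is then heated in chlorobenzene at about 130 °C to bring about the thermal 1,2-interchange of trans-diaxial vicinal halogens (diaxial to diequatorial rearrangement through the same bromonium chloride ion pair). The diaxial isomer can re-ionise because its halogens are antiperiplanar, whereas the diequatorial tertiary chloride 17 cannot, so the material should collect as 17.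

Step 7. What may go wrong: the hindered lactol may stay ring-closed so that oxidative addition is slow, and the tertiary alkylrhodium hydride may undergo β-hydride elimination instead of reductive elimination. The fallback sets out from 9 and returns at 11, and replaces the decarbonylation by a radical decarboxylation.
- Saponification (LiOH, THF/H2O) should give lithium (1R)-1-[(2R,3R,5R)-5-bromo-3-hydroxy-2,6,6-trimethyloxan-2-yl]-4-methylcyclohex-3-ene-1-carboxylate F2.
- Exhaustive silylation (Et3SiOTf, 2,6-lutidine) should give triethylsilyl (1R)-1-[(2R,3R,5R)-5-bromo-2,6,6-trimethyl-3-(triethylsilyloxy)oxan-2-yl]-4-methylcyclohex-3-ene-1-carboxylate F3.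
- Cleavage of the silyl ester (K2CO3, MeOH/H2O) should give (1R)-1-[(2R,3R,5R)-5-bromo-2,6,6-trimethyl-3-(triethylsilyloxy)oxan-2-yl]-4-methylcyclohex-3-ene-1-carboxylic acid F4, which cannot relactonise.
- Coupling with N-hydroxypyridine-2-thione (DCC) should give the Barton ester 2-thioxopyridin-1(2H)-yl (1R)-1-[(2R,3R,5R)-5-bromo-2,6,6-trimethyl-3-(triethylsilyloxy)oxan-2-yl]-4-methylcyclohex-3-ene-1-carboxylate F5.
- Photolysis with t-BuSH (Barton decarboxylation) should give triethyl{[(2R,3R,5R)-5-bromo-2,6,6-trimethyl-2-[(1S)-4-methylcyclohex-3-en-1-yl]oxan-3-yl]oxy}silane F6 together with its C6 epimer, because the planar C6 radical is reduced from both faces; the epimer is removed by chromatography.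
- Bu4NF then frees 11.

Step 4. What may go wrong: competing 5-exo closure at C10 (an oxolane with a tertiary bromide) and incomplete facial selectivity at C10. The fallback sets out from 6 and returns at 7, and separates ring closure from bromination. Hg(OCOCF3)2 in MeNO2 at 0 °C, then aqueous KBr, should give bromo[(3aR,6R,7aR)-3a,5,5-trimethyl-3-methylidene-2-oxohexahydro-2H-furo[3,2-b]pyran-6-yl]mercury F7 by reversible Markovnikov (6-endo) oxymercuration, which funnels to the chair with equatorial C–Hg. Br2 and LiBr in pyridine (electrophilic bromodemercuration with retention) should then give 7.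

**Further compounds**

F1 | step 11 | (2R,3R,5R)-5-bromo-2-[(1S,3R,4R)-4-bromo-3-chloro-4-methylcyclohexyl]-2,6,6-trimethyloxan-3-yl acetate | CC(=O)O[C@@H]1C[C@@H](Br)C(C)(C)O[C@]1(C)[C@H]1CC[C@@](C)(Br)[C@H](Cl)C1
F2 | step 7 | lithium (1R)-1-[(2R,3R,5R)-5-bromo-3-hydroxy-2,6,6-trimethyloxan-2-yl]-4-methylcyclohex-3-ene-1-carboxylate | O[C@@H]1C[C@@H](Br)C(C)(C)O[C@]1(C)[C@@]1(C(=O)[O-])CCC(C)=CC1.[Li+]
F3 | step 7 | triethylsilyl (1R)-1-[(2R,3R,5R)-5-bromo-2,6,6-trimethyl-3-(triethylsilyloxy)oxan-2-yl]-4-methylcyclohex-3-ene-1-carboxylate | CC[Si](CC)(CC)O[C@@H]1C[C@@H](Br)C(C)(C)O[C@]1(C)[C@@]1(C(=O)O[Si](CC)(CC)CC)CCC(C)=CC1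
F4 | step 7 | (1R)-1-[(2R,3R,5R)-5-bromo-2,6,6-trimethyl-3-(triethylsilyloxy)oxan-2-yl]-4-methylcyclohex-3-ene-1-carboxylic acid | CC[Si](CC)(CC)O[C@@H]1C[C@@H](Br)C(C)(C)O[C@]1(C)[C@@]1(C(=O)O)CCC(C)=CC1
F5 | step 7 | 2-thioxopyridin-1(2H)-yl (1R)-1-[(2R,3R,5R)-5-bromo-2,6,6-trimethyl-3-(triethylsilyloxy)oxan-2-yl]-4-methylcyclohex-3-ene-1-carboxylate | CC[Si](CC)(CC)O[C@@H]1C[C@@H](Br)C(C)(C)O[C@]1(C)[C@@]1(C(=O)On2ccccc2=S)CCC(C)=CC1
F6 | step 7 | triethyl{[(2R,3R,5R)-5-bromo-2,6,6-trimethyl-2-[(1S)-4-methylcyclohex-3-en-1-yl]oxan-3-yl]oxy}silane | CC[Si](CC)(CC)O[C@@H]1C[C@@H](Br)C(C)(C)O[C@]1(C)[C@H]1CCC(C)=CC1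
F7 | step 4 | bromo[(3aR,6R,7aR)-3a,5,5-trimethyl-3-methylidene-2-oxohexahydro-2H-furo[3,2-b]pyran-6-yl]mercury | C=C1C(=O)O[C@@H]2C[C@@H]([Hg]Br)C(C)(C)O[C@]12C
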